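**Two times.** Set the 30 min allowed in this flask against the estimated time for its scarcer charge to be consumed: that comparison is the ground for expecting this flask to be still moving at the asked time or to have stopped.

- oak: starting material 0.70 M; coupling partner 1.12 M; run made earlier
- flask: starting material 1.4 M; coupling partner 1.12 M; time 30 min

oak run (percent of the starting material charged)

| time / min | starting material / % | first product / % |
|---|---|---|
| 1.50 | 35.3 | 16.7 |
| 3.00 | 17.6 | 13.8 |
| 5.00 | 9.9 | 8.0 |
| 6.00 | 5.7 | 7.2 |
| 8.00 | 7.0 | 6.2 |
| 10.0 | 5.7 | 4.4 |

(each reading ± 1 percentage point)



1. starting material at 30 min, in percent of the starting material charged
2. first product at 30 min, in percent of the starting material charged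
3. other mono adduct at 30 min, in percent of the starting material charged
4. bis adduct at 30 min, in percent of the starting material charged

**Clearing time.** In the flask the coupling partner is the limiting reagent, its 1.12 M standing below the 1.4 M of starting material, so the partner's clock is the one to read. The oak run lends the rate: its first reading, 35.3% at 1.50 min, is read as one e-fold of starting material in 1.44 min from a partner charge of 1.12 M, with the scatter of a reading. Call one e-fold of the scarcer species, the larger charge held as charged, the clearing time; if the rate is proportional to each concentration, it goes inversely with the larger charge, so the estimate for the flask is 1.15 min as its clearing time. The time allowed is 26.1 clearing times, so this reckoning expects the flask to stand at its stopping point by the asked time, with starting material remaining.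

**Forecast, result.** The forecast, holding that “30 min is the end state”, gave 39.7% starting material, 17% first product, 24% other mono adduct and 19.5% bis adduct. The flask gives 16.0%, 0.0242%, 23.5% and 11.2%.

    coupling partner + other mono adduct → bis adduct + by-product (k = 0.00570 /M/s)
    coupling partner + first product → over-reaction product (k = 0.00800 /M/s)
    starting material + first product → side product (k = 0.0130 /M/s)
    starting material + coupling partner ⇌ first product + by-product (K = 2.90, k = 0.00690 /M/s)
    starting material + coupling partner → other mono adduct + by-product (k = 0.00680 /M/s)
    coupling partner + first product → bis adduct + by-product (k = 3.00 × 10⁻⁴ /M/s)

**The neighbour.** The flask keeps 0.0422% of its partner charge at 30.0 min, and at 300 min its starting material still stands at 16.0%. With 2.8 M of partner the neighbour turns the roles round: starting material is the scarcer charge, and the same reckoning gives a clearing time of 0.575 min, or 52.2 of them in the time allowed. That neighbour flask at 30.0 min holds 0.0193% starting material, 14.2% of its own partner charge and 51.1% bis adduct.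

The readings stem from a simulated flask with constants of no real substance, and the scatter is random.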